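## Retrosynthetic overview

1. Diacarperoxide B (15) ⇐ ozonolysis of the tetrasubstituted cyclohexene in 14; the 2,2-dimethyl-1,6-diketone stays masked as the dihydro-β-ionone ring until the last step.
2. The 1,2-dioxane (the only ring formed) ⇐ C6–O bond by an enantioselective Brønsted-acid 6-exo cyclisation of the C3 hydroperoxide 13 onto the C6=CH2 alkene (sets C6).
3. C3–OO and C2–Me ⇐ primary-amine iminium peroxidation/protonation of the achiral (E)-2-methyl enal 7 with a cleavable hydroperoxide (sets C3 and C2 first).
4. Enal 7 ⇐ cross-metathesis with methacrolein ⇐ Wittig methylenation ⇐ kinetic allylation of dihydro-β-ionone.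
5. Ring order: cyclohexene present from the start, dioxane closed in step 9, cyclohexene cleaved in step 10.

Assumption: hydroperoxide 9 is not a catalogue reagent, so its one-step preparation is counted (step 4).
Assumption: the catalyst antipodes named in step 5 give the sense shown; if they give the opposite sense, the (pseudo)enantiomeric catalyst is used. In step 9, the sense of induction is to be established on the first run.

## Route

**Step 1**
Reactants: 1, dihydro-β-ionone [4-(2,6,6-trimethylcyclohex-1-en-1-yl)butan-2-one]; 2, allyl bromide
Product: 3, 1-(2,6,6-trimethylcyclohex-1-en-1-yl)hept-6-en-3-one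
Conditions: LDA, THF, −78 °C; then 2, DMPU, −78 → −20 °C
Reagents that add atoms: allyl bromide (2), C=CCBr
Why: Kinetic deprotonation at the methyl group gives the terminal lithium enolate, which is allylated by SN2 (enolate alkylation); no stereocentre is formed.

**Step 2**
Reactants: 3; 4, methyltriphenylphosphonium bromide
Product: 5, 1,3,3-trimethyl-2-(3-methylidenehept-6-en-1-yl)cyclohex-1-ene
Conditions: 4, KOtBu, THF, 0 °C → rt
Reagents that add atoms: methyltriphenylphosphonium bromide (4), [Br-].C[P+](c1ccccc1)(c1ccccc1)c1ccccc1
Why: Wittig methylenation of an unhindered dialkyl ketone; the CH2 installed here becomes the C6 methyl of the target.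

**Step 3**
Reactants: 5; 6, methacrolein
Product: 7, (2E)-2-methyl-6-methylidene-8-(2,6,6-trimethylcyclohex-1-en-1-yl)oct-2-enal
Conditions: Hoveyda–Grubbs II (5 mol %), 6 (8 equiv), CH2Cl2, 40 °C
Reagents that add atoms: methacrolein (6), CC(=C)C=O
Why: Olefin cross-metathesis engages only the monosubstituted alkene (the 1,1-disubstituted and tetrasubstituted alkenes are inert) and gives the thermodynamic E trisubstituted enal.

**Step 4**
Reactants: 8, 2,3-dimethylbut-2-ene
Product: 9, 2-methoxypropan-2-yl hydroperoxide
Conditions: O3, CH2Cl2/MeOH, −78 °C; N2 purge; used as a cold solution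
Reagents that add atoms: ozone, [O-][O+]=O; methanol, CO
Why: Ozonolysis in methanol, where the acetone carbonyl oxide (Criegee intermediate) is trapped by MeOH to give the α-methoxy hydroperoxide, a masked H2O2.

**Step 5**
Reactants: 7; 9
Product: 10, (2S,3S)-3-[(2-methoxypropan-2-yl)peroxy]-2-methyl-6-methylidene-8-(2,6,6-trimethylcyclohex-1-en-1-yl)octanal
Conditions: 9-amino-9-deoxy-epi-quinine (10 mol %), (R)-TRIP (20 mol %), 9 (2 equiv), toluene, −10 °C; used crude
Reagents that add atoms: 2-methoxypropan-2-yl hydroperoxide (9), COC(C)(C)OO
Why: Proposed new method: the primary amine forms the iminium ion of the α-branched (E)-enal, the ammonium/phosphate-bound hydroperoxide adds to the C3 Si face, and the same ion pair protonates the enamine at C2 from the same side (net syn addition of ROO–H across the E alkene gives the anti (2S,3S) product), with low temperature favouring protonation over 3-exo epoxide closure; the closest known reactions are amine-catalysed asymmetric peroxidation of β-substituted enals and enones with hydroperoxides and cinchona-amine/phosphoric-acid epoxidation of α-branched enals.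

**Step 6**
Reactants: 10
Product: 11, (2S,3S)-3-[(2-methoxypropan-2-yl)peroxy]-2-methyl-6-methylidene-8-(2,6,6-trimethylcyclohex-1-en-1-yl)octanoic acid
Conditions: NaClO2, NaH2PO4, 2-methyl-2-butene (large excess), t-BuOH/H2O, 0 °C
Reagents that add atoms: sodium chlorite, [Na+].[O-]Cl=O
Why: Pinnick oxidation is buffered and non-basic, so C2 does not epimerise and the β-peroxide does not eliminate, while the scavenger protects the alkenes from HOCl.

**Step 7**
Reactants: 11
Product: 12, methyl (2S,3S)-3-[(2-methoxypropan-2-yl)peroxy]-2-methyl-6-methylidene-8-(2,6,6-trimethylcyclohex-1-en-1-yl)octanoate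
Conditions: TMSCHN2, PhMe/MeOH, 0 °C
Reagents that add atoms: (trimethylsilyl)diazomethane, C[Si](C)(C)C=[N+]=[N-]
Why: Neutral O-methylation of the carboxylic acid (diazoalkane esterification) avoids any enolate and therefore any β-elimination of the peroxide.

**Step 8**
Reactants: 12
Product: 13, methyl (2S,3S)-3-hydroperoxy-2-methyl-6-methylidene-8-(2,6,6-trimethylcyclohex-1-en-1-yl)octanoate
Conditions: PPTS (10 mol %), MeOH, 0 °C → rt
Reagents that add atoms: none
Why: Mild acid transketalisation removes the peroxyketal as 2,2-dimethoxypropane and frees the secondary hydroperoxide without touching the alkenes or stereocentres.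

**Step 9**
Reactants: 13
Product: 14, methyl (2S)-2-{(3S,6S)-6-methyl-6-[2-(2,6,6-trimethylcyclohex-1-en-1-yl)ethyl]-1,2-dioxan-3-yl}propanoate
Conditions: IDPi (confined BINOL-derived N-triflyl imidodiphosphorimidate, 5 mol %; the antipode that furnishes (6S)-14), cyclohexane/CHCl3, rt
Reagents that add atoms: none
Why: Proposed new method: the confined chiral acid hydrogen-bonds the OOH group and effects a concerted, asynchronous Markovnikov protonation of the CH2 terminus with 6-exo C6–O bond formation inside its pocket, choosing the alkene face that places the new methyl trans to the C3 side chain; the closest known reaction is IDPi-catalysed asymmetric intramolecular hydroalkoxylation of unactivated 1,1-disubstituted alkenes to 2-methyl-2-alkyl cyclic ethers.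

**Step 10**
Reactants: 14
Product: 15, Diacarperoxide B, methyl (2S)-2-[(3S,6R)-6-(4,4-dimethyl-3,8-dioxononyl)-6-methyl-1,2-dioxan-3-yl]propanoate
Conditions: O3, CH2Cl2/MeOH, −78 °C; then Me2S, −78 °C → rt
Reagents that add atoms: ozone, [O-][O+]=O
Why: Ozonolysis with reductive work-up cleaves the only remaining alkene to the two ketones, while the dialkyl peroxide and ester are inert to O3 and Me2S; no stereocentre is touched (C6 changes from S to R only because the CIP priorities change).

## Compound list

1 | dihydro-β-ionone | CC(=O)CCC1=C(C)CCCC1(C)C | starting material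
2 | allyl bromide | C=CCBr | starting material
3 | 1-(2,6,6-trimethylcyclohex-1-en-1-yl)hept-6-en-3-one | C=CCCC(=O)CCC1=C(C)CCCC1(C)C | intermediate
4 | methyltriphenylphosphonium bromide | [Br-].C[P+](c1ccccc1)(c1ccccc1)c1ccccc1 | starting material
5 | 1,3,3-trimethyl-2-(3-methylidenehept-6-en-1-yl)cyclohex-1-ene | C=CCCC(=C)CCC1=C(C)CCCC1(C)C | intermediate
6 | methacrolein | CC(=C)C=O | starting material
7 | (2E)-2-methyl-6-methylidene-8-(2,6,6-trimethylcyclohex-1-en-1-yl)oct-2-enal | O=C/C(C)=C/CCC(=C)CCC1=C(C)CCCC1(C)C | intermediate
8 | 2,3-dimethylbut-2-ene | CC(C)=C(C)C | starting material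
9 | 2-methoxypropan-2-yl hydroperoxide | COC(C)(C)OO | intermediate (reagent)
10 | (2S,3S)-peroxyketal aldehyde | O=C[C@@H](C)[C@@H](OOC(C)(C)OC)CCC(=C)CCC1=C(C)CCCC1(C)C | intermediate
11 | (2S,3S)-peroxyketal acid | OC(=O)[C@@H](C)[C@@H](OOC(C)(C)OC)CCC(=C)CCC1=C(C)CCCC1(C)C | intermediate
12 | (2S,3S)-peroxyketal methyl ester | COC(=O)[C@@H](C)[C@@H](OOC(C)(C)OC)CCC(=C)CCC1=C(C)CCCC1(C)C | intermediate
13 | methyl (2S,3S)-3-hydroperoxy-2-methyl-6-methylidene-8-(2,6,6-trimethylcyclohex-1-en-1-yl)octanoate | COC(=O)[C@@H](C)[C@@H](OO)CCC(=C)CCC1=C(C)CCCC1(C)C | intermediate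
14 | methyl (2S)-2-{(3S,6S)-6-methyl-6-[2-(2,6,6-trimethylcyclohex-1-en-1-yl)ethyl]-1,2-dioxan-3-yl}propanoate | COC(=O)[C@@H](C)[C@@H]1CC[C@](C)(CCC2=C(C)CCCC2(C)C)OO1 | intermediate
15 | Diacarperoxide B | COC(=O)[C@@H](C)[C@@H]1CC[C@](C)(CCC(=O)C(C)(C)CCCC(C)=O)OO1 | target

## Summary

Total step count: 10 (including the one-step preparation of reagent 9).
Longest linear sequence: 9 steps (1 → 3 → 5 → 7 → 10 → 11 → 12 → 13 → 14 → 15).

Steps most likely to fail:

1. **Step 5 (proposed new method).** Risks are epoxide formation instead of peroxide, and poor C2 selectivity in the enamine protonation. Fallback (known chemistry): build C2–C3 by C–C bond formation instead. A chiral-phosphoric-acid-catalysed (Z)-crotylboration of 4-methylidene-6-(2,6,6-trimethylcyclohex-1-en-1-yl)hexanal gives the syn homoallylic alcohol. C3 is then inverted to the anti hydroperoxide via the triflate and H2O2. After ring closure the vinyl group becomes CO2Me in the final ozonolysis, followed by Pinnick oxidation and TMSCHN2.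

2. **Step 9 (proposed new method).** Risks are competing protonation of the tetrasubstituted cyclohexene, acid-induced hydroperoxide decomposition, and mismatched double induction. Fallback (known chemistry): classical cycloperoxymercuration–demercuration (Hg(OAc)2, CH2Cl2; then Bu3SnH or NaBH4). This is not expected to be selective at C6, so the C6 epimers would be separated by chromatography.

3. **Step 6.** Risks are premature loss of the acid-labile peroxyketal (giving a cyclic peroxy-hemiacetal) and HOCl attack on the electron-rich cyclohexene. Fallback: change the oxidation-state strategy. Reduce aldehyde 10 in situ with NaBH4, carry C1 as its acetate through steps 8–9, and oxidise to the acid only after the dioxane is formed (TEMPO/PhI(OAc)2, then NaClO2), then esterify.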